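**Retrosynthetic overview**
- The target is a cyclohexenetriol ring (C1–C6) carrying a C17 chain; the last operations are a hydroxyl-directed reduction of a C5 ketone (the oxidation level at which C6 is nucleophilic) and removal of a PMB group from O4.
- Two bonds are disconnected in one step, C1–chain and C6–C1: the (E)-heptadec-12-enyl Grignard reagent opens a six-carbon enol lactone and the enolate set free closes the carbocycle, creating the quaternary C1 carbinol.
- Enabling feature: the six-membered enol-lactone ring O–C1(=O)–C2=C3–C4(OPMB)–C5(=C6H2). It locks C2=C3 cis, makes C1 an acylating carbonyl, and hides a regiodefined C5=C6 enolate as the leaving group; the C4 ether oxygen is meant to steer the metal and hence the C1 configuration.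
- The enol lactone comes from (R)-glyceraldehyde acetonide: C5≡C6 by Ohira–Bestmann homologation, C1–C3 by Still–Gennari Z-olefination, ring by 6-exo-dig cyclisation of the alkynoic acid (AuCl). The chain bromide comes from a B-alkyl Suzuki coupling.
- Ring order: temporary lactone ring first (step 8), carbocycle second (step 9); the lactone ring is consumed in the step that forms the carbocycle.

Key step: step 9

Remark: C1–C6 denote the ring carbons of the target (C1 tertiary carbinol, C2=C3 alkene, C4 and C5 secondary carbinols, C6 methylene); PMB is 4-methoxybenzyl; (E)-1-iodohex-1-ene and (R)-2,2-dimethyl-1,3-dioxolane-4-carbaldehyde (freshly distilled) are taken as catalogue compounds.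

**Route**

Step 1
Reactants: 1 11-bromoundec-1-ene; 2 (E)-1-iodohex-1-ene
Product: 4 (E)-17-bromoheptadec-5-ene, via B-(11-bromoundecyl)-9-borabicyclo[3.3.1]nonane 3 (not isolated)
Conditions: 9-BBN, THF, 0 °C to rt; then 2, PdCl2(dppf) (3 mol %), AsPh3, Cs2CO3, DMF/THF/H2O, rt
Reagents that add atoms: none
Why: B-alkyl Suzuki–Miyaura coupling, in which anti-Markovnikov hydroboration of the terminal alkene is followed by sp3–sp2 coupling with retention of the E geometry of the vinyl iodide, the primary alkyl bromide being inert to zerovalent palladium with dppf at room temperature.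

Step 2
Reactants: 5 (R)-2,2-dimethyl-1,3-dioxolane-4-carbaldehyde
Product: 6 (S)-4-ethynyl-2,2-dimethyl-1,3-dioxolane
Conditions: MeC(O)C(N2)P(O)(OMe)2, K2CO3, MeOH, 0 °C to rt
Reagents that add atoms: dimethyl (1-diazo-2-oxopropyl)phosphonate, CC(=O)C(=[N+]=[N-])P(=O)(OC)OC
Why: Ohira–Bestmann (Seyferth–Gilbert) homologation turns the aldehyde into the terminal alkyne under mild conditions that should leave the α-alkoxy stereocentre untouched (the descriptor changes from R to S only through the CIP ranking).

Step 3
Reactants: 6 (S)-4-ethynyl-2,2-dimethyl-1,3-dioxolane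
Product: 8 (4S)-4-ethynyl-2-(4-methoxyphenyl)-1,3-dioxolane (mixture at C2), via (S)-but-3-yne-1,2-diol 7 (not isolated)
Conditions: TsOH·H2O (cat.), MeOH, rt; evaporate; then 4-MeOC6H4CH(OMe)2, CSA (cat.), CH2Cl2, rt
Reagents that add atoms: 4-methoxybenzaldehyde dimethyl acetal, COc1ccc(C(OC)OC)cc1
Why: Acid-catalysed transacetalisation (methanolysis of the acetonide, then acetal formation on the 1,2-diol) installs the 4-methoxybenzylidene acetal needed for a regioselective reductive opening, the acetal carbon configuration being irrelevant.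

Step 4
Reactants: 8 (4S)-4-ethynyl-2-(4-methoxyphenyl)-1,3-dioxolane
Product: 9 (S)-2-[(4-methoxybenzyl)oxy]but-3-yn-1-ol
Conditions: iBu2AlH (3 equiv), CH2Cl2, −78 to 0 °C; aq. KNaC4H4O6 work-up
Reagents that add atoms: none
Why: Regioselective reductive opening of the 4-methoxybenzylidene acetal, in which aluminium binds the less hindered primary oxygen and hydride reduces the resulting oxocarbenium ion, should leave the PMB group on the secondary oxygen and the primary alcohol free.

Step 5
Reactants: 9 (S)-2-[(4-methoxybenzyl)oxy]but-3-yn-1-ol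
Product: 10 (S)-2-[(4-methoxybenzyl)oxy]but-3-ynal
Conditions: Dess–Martin periodinane, CH2Cl2, 0 °C; crude aldehyde used at once
Reagents that add atoms: none
Why: Dess–Martin oxidation is base-free and therefore suited to an epimerisable α-alkoxy aldehyde, which is carried forward without purification.

Step 6
Reactants: 10 (S)-2-[(4-methoxybenzyl)oxy]but-3-ynal
Product: 11 methyl (2Z,4R)-4-[(4-methoxybenzyl)oxy]hex-2-en-5-ynoate
Conditions: (CF3CH2O)2P(O)CH2CO2Me, KN(SiMe3)2, 18-crown-6, THF, −78 °C
Reagents that add atoms: methyl bis(2,2,2-trifluoroethyl)phosphonoacetate, COC(=O)CP(=O)(OCC(F)(F)F)OCC(F)(F)F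
Why: Still–Gennari modification of the Horner–Wadsworth–Emmons olefination, in which the trifluoroethyl phosphonate under dissociating conditions at −78 °C eliminates kinetically to the Z-enoate while the low temperature protects the adjacent stereocentre.

Step 7
Reactants: 11 methyl (2Z,4R)-4-[(4-methoxybenzyl)oxy]hex-2-en-5-ynoate
Product: 12 (2Z,4R)-4-[(4-methoxybenzyl)oxy]hex-2-en-5-ynoic acid
Conditions: LiOH·H2O, THF/H2O, 0 °C; then 1 M HCl to pH 3
Reagents that add atoms: lithium hydroxide, [Li+].[OH-]
Why: Ester saponification, in which the Z geometry is retained and the acid cannot lactonise to a butenolide because O4 is blocked as its PMB ether.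

Step 8
Reactants: 12 (2Z,4R)-4-[(4-methoxybenzyl)oxy]hex-2-en-5-ynoic acid
Product: 13 (5R)-5-[(4-methoxybenzyl)oxy]-6-methylidene-5,6-dihydro-2H-pyran-2-one
Conditions: AuCl (5 mol %), K2CO3 (10 mol %), MeCN, rt; filtration through neutral alumina, used at once
Reagents that add atoms: none
Why: Cycloisomerisation of an alkynoic acid by monovalent gold, in which the carboxylate oxygen adds anti to the activated terminal alkyne in the 6-exo-dig (Markovnikov) mode, favoured because the cis alkene holds acid and alkyne together, and protodeauration releases the exocyclic enol lactone.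

Step 9
Reactants: 4 (E)-17-bromoheptadec-5-ene; 13 (5R)-5-[(4-methoxybenzyl)oxy]-6-methylidene-5,6-dihydro-2H-pyran-2-one
Product: 16 (3R,6R)-3-[(E)-heptadec-12-en-1-yl]-3-hydroxy-6-[(4-methoxybenzyl)oxy]cyclohex-4-en-1-one, via (E)-heptadec-12-enylmagnesium bromide 14 (not isolated), via open-chain bromomagnesium keto enolate 15 (not isolated)
Conditions: 4, Mg, THF, 45 °C; then added slowly (1.05 equiv) to 13 and anhydrous CeCl3 (1.5 equiv), THF, −78 °C; AcOH, −78 °C
Reagents that add atoms: none
Why: Proposed new method: the cerium-modified Grignard reagent adds 1,2 to the lactone carbonyl C1 and the tetrahedral adduct collapses by expelling the enol oxygen, which in one event unveils the C1 ketone and a regiodefined C5=C6 enolate that the cis C2=C3 bond inherited from the lactone ring holds next to it; C6 then adds to C1. The closest known reactions are the Fujimoto–Belleau annulation (Grignard reagent plus enol lactone), the cleavage of enol esters by organometallics to regiodefined enolates, and the Ferrier carbocyclization, which makes the same C6–C1 aldol bond from hex-5-enopyranosides. The only ring closed is the cyclohexene, by a 6-(enolendo)-exo-trig aldol addition. The new C1 stereocentre is controlled by C4: cerium or magnesium is expected to bridge the C1 carbonyl oxygen and the C4 PMB-ether oxygen, which the cis alkene places side by side, so that C5 and with it C6 reach the carbonyl face opposite the metal and O1 ends cis to O4 with the chain pseudo-equatorial. The step needs 1,2-addition rather than 1,4-addition or γ-deprotonation (secured by CeCl3 and −78 °C), a single addition (the enol ester is far more electrophilic than an alkyl ester and the intramolecular aldol should outrun a second intermolecular addition when the reagent is added slowly), and the right aldol regiochemistry (fixed because the enolate is born at C5=C6 and trapped before proton transfer). Quenching cold with acetic acid should prevent retro-aldol equilibration and dehydration of the ketol.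

Step 10
Reactants: 16 (3R,6R)-3-[(E)-heptadec-12-en-1-yl]-3-hydroxy-6-[(4-methoxybenzyl)oxy]cyclohex-4-en-1-one
Product: 17 (1R,4R,5R)-1-[(E)-heptadec-12-en-1-yl]-4-[(4-methoxybenzyl)oxy]cyclohex-2-ene-1,5-diol
Conditions: Me4NBH(OAc)3, MeCN/AcOH (1:1), −30 °C
Reagents that add atoms: none
Why: Evans–Saksena hydroxyl-directed reduction, in which the C1 hydroxyl exchanges onto boron and delivers hydride intramolecularly to the face of the C5 ketone syn to O1, should give the 1,3-anti diol, that is (5R) with the new hydroxyl trans to both O1 and the C4 ether.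

Step 11
Reactants: 17 (1R,4R,5R)-1-[(E)-heptadec-12-en-1-yl]-4-[(4-methoxybenzyl)oxy]cyclohex-2-ene-1,5-diol
Product: 18 (1R,4R,5R)-1-[(E)-heptadec-12-en-1-yl]cyclohex-2-ene-1,4,5-triol
Conditions: DDQ, CH2Cl2/pH 7 phosphate buffer (10:1), 0 °C
Reagents that add atoms: none
Why: Oxidative PMB-ether cleavage by DDQ (hydride abstraction from the electron-rich benzylic position, then hydrolysis) is selective for the PMB group and should leave both alkenes and the tertiary allylic alcohol untouched.

**Compound list**
1 | 11-bromoundec-1-ene | C=CCCCCCCCCCBr | starting material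
2 | (E)-1-iodohex-1-ene | CCCC/C=C/I | starting material
3 | B-(11-bromoundecyl)-9-borabicyclo[3.3.1]nonane | BrCCCCCCCCCCCB1C2CCCC1CCC2 | intermediate
4 | (E)-17-bromoheptadec-5-ene | CCCC/C=C/CCCCCCCCCCCBr | intermediate
5 | (R)-2,2-dimethyl-1,3-dioxolane-4-carbaldehyde | O=C[C@H]1COC(C)(C)O1 | starting material
6 | (S)-4-ethynyl-2,2-dimethyl-1,3-dioxolane | C#C[C@H]1COC(C)(C)O1 | intermediate
7 | (S)-but-3-yne-1,2-diol | C#C[C@H](O)CO | intermediate
8 | (4S)-4-ethynyl-2-(4-methoxyphenyl)-1,3-dioxolane (mixture at C2) | C#C[C@H]1COC(c2ccc(OC)cc2)O1 | intermediate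
9 | (S)-2-[(4-methoxybenzyl)oxy]but-3-yn-1-ol | C#C[C@H](OCc1ccc(OC)cc1)CO | intermediate
10 | (S)-2-[(4-methoxybenzyl)oxy]but-3-ynal | C#C[C@H](OCc1ccc(OC)cc1)C=O | intermediate
11 | methyl (2Z,4R)-4-[(4-methoxybenzyl)oxy]hex-2-en-5-ynoate | C#C[C@H](OCc1ccc(OC)cc1)/C=C\C(=O)OC | intermediate
12 | (2Z,4R)-4-[(4-methoxybenzyl)oxy]hex-2-en-5-ynoic acid | C#C[C@H](OCc1ccc(OC)cc1)/C=C\C(=O)O | intermediate
13 | (5R)-5-[(4-methoxybenzyl)oxy]-6-methylidene-5,6-dihydro-2H-pyran-2-one | C=C1OC(=O)C=C[C@H]1OCc2ccc(OC)cc2 | intermediate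
14 | (E)-heptadec-12-enylmagnesium bromide | CCCC/C=C/CCCCCCCCCCC[Mg]Br | intermediate
15 | bromomagnesium C1=C2 enolate of (3R,4Z,18E)-3-[(4-methoxybenzyl)oxy]tricosa-4,18-diene-2,6-dione (the counter-ion may equally be cerium) | CCCC/C=C/CCCCCCCCCCCC(=O)/C=C\[C@@H](OCc1ccc(OC)cc1)C(=C)O[Mg]Br | intermediate
16 | (3R,6R)-3-[(E)-heptadec-12-en-1-yl]-3-hydroxy-6-[(4-methoxybenzyl)oxy]cyclohex-4-en-1-one | CCCC/C=C/CCCCCCCCCCC[C@]1(O)C=C[C@@H](OCc2ccc(OC)cc2)C(=O)C1 | intermediate
17 | (1R,4R,5R)-1-[(E)-heptadec-12-en-1-yl]-4-[(4-methoxybenzyl)oxy]cyclohex-2-ene-1,5-diol | CCCC/C=C/CCCCCCCCCCC[C@]1(O)C=C[C@@H](OCc2ccc(OC)cc2)[C@H](O)C1 | intermediate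
18 | (1R,4R,5R)-1-[(E)-heptadec-12-en-1-yl]cyclohex-2-ene-1,4,5-triol | CCCC/C=C/CCCCCCCCCCC[C@]1(O)C=C[C@@H](O)[C@H](O)C1 | target

**Step count**
Total: 11 steps. Longest linear sequence: 10 steps (5 to 18, steps 2–11); the chain bromide 4 is made in one step and joins at step 9.

**Steps most likely to fail**

Step 9. The organometallic may deprotonate the γ-position (C4–H) of the enol lactone, which would tautomerise it to the aromatic 2-pyranone and erase the C4 stereocentre. Facial selectivity at C1 may also be poor if the metal does not bridge O1 and O4. The fallback uses known chemistry, sets out from acid 12 and Grignard reagent 14, and returns at 16. Acid 12 is converted into its Weinreb amide, (2Z,4R)-N-methoxy-4-[(4-methoxybenzyl)oxy]-N-methylhex-2-en-5-ynamide F1 (EDC·HCl, MeNHOMe·HCl, N-methylmorpholine, CH2Cl2). After deprotonation of the alkyne C–H with i-PrMgCl, 14 adds once to give the Z-enynone (3R,4Z,18E)-3-[(4-methoxybenzyl)oxy]tricosa-4,18-dien-1-yn-6-one F2. AuCl in dry MeOH then closes the ketone oxygen onto the alkyne (6-exo-dig) with capture of methanol, giving the methyl ketoside (5R)-2-[(E)-heptadec-12-en-1-yl]-2-methoxy-5-[(4-methoxybenzyl)oxy]-6-methylidene-5,6-dihydro-2H-pyran F3, an analogue of a hex-5-enopyranoside. Ferrier carbocyclization (Hg(OCOCF3)2 cat., acetone/H2O, rt) forms the same C6–C1 bond through the α-mercurio ketone under near-neutral conditions and should give 16.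

Step 8. Trace acid or base may move the exocyclic double bond into the ring, turning the enol lactone into the aromatic 2-pyranone with loss of the C4 stereocentre; 7-endo closure may also compete. The fallback sets out from 12 and returns at 13. Semihydrogenation of the terminal alkyne (H2, Pd/CaCO3 poisoned with Pb(OAc)2, quinoline) gives (2Z,4S)-4-[(4-methoxybenzyl)oxy]hexa-2,5-dienoic acid F4. Iodolactonisation (I2, NaHCO3, MeCN, 0 °C, 6-exo) gives (5R)-6-(iodomethyl)-5-[(4-methoxybenzyl)oxy]-5,6-dihydro-2H-pyran-2-one F5, as a C6 mixture that does not matter. Dehydroiodination with AgF in pyridine, the standard way to exocyclic enol ethers of pyranosides, should give 13 without gold or protic acid.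

Step 10. The tertiary C1 hydroxyl may exchange onto boron too slowly, so that acid-promoted dehydration of the β,γ-unsaturated ketol (aromatisation to a phenol) overtakes hydride delivery. The fallback sets out from 16 and returns at 17. Ketol 16 is reduced under neutral Luche conditions (NaBH4, CeCl3·7H2O, MeOH, −78 °C), where the pseudo-axial C1 oxygen is expected to block axial attack and lead to the C5 epimer (1R,4R,5S)-1-[(E)-heptadec-12-en-1-yl]-4-[(4-methoxybenzyl)oxy]cyclohex-2-ene-1,5-diol F6. Mitsunobu inversion of the secondary C5 hydroxyl (4-nitrobenzoic acid, PPh3, DIAD, THF; the tertiary hydroxyl does not react) gives (1R,2R,5R)-5-[(E)-heptadec-12-en-1-yl]-5-hydroxy-2-[(4-methoxybenzyl)oxy]cyclohex-3-en-1-yl 4-nitrobenzoate F7. Methanolysis (K2CO3, MeOH) returns 17.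

**Further compounds**
F1 | step 9 | (2Z,4R)-N-methoxy-4-[(4-methoxybenzyl)oxy]-N-methylhex-2-en-5-ynamide | C#C[C@H](OCc1ccc(OC)cc1)/C=C\C(=O)N(C)OC
F2 | step 9 | (3R,4Z,18E)-3-[(4-methoxybenzyl)oxy]tricosa-4,18-dien-1-yn-6-one | C#C[C@H](OCc1ccc(OC)cc1)/C=C\C(=O)CCCCCCCCCCC/C=C/CCCC
F3 | step 9 | (5R)-2-[(E)-heptadec-12-en-1-yl]-2-methoxy-5-[(4-methoxybenzyl)oxy]-6-methylidene-5,6-dihydro-2H-pyran (mixture at C2) | C=C1OC(OC)(CCCCCCCCCCC/C=C/CCCC)C=C[C@H]1OCc2ccc(OC)cc2
F4 | step 8 | (2Z,4S)-4-[(4-methoxybenzyl)oxy]hexa-2,5-dienoic acid | C=C[C@H](OCc1ccc(OC)cc1)/C=C\C(=O)O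
F5 | step 8 | (5R)-6-(iodomethyl)-5-[(4-methoxybenzyl)oxy]-5,6-dihydro-2H-pyran-2-one (mixture at C6) | ICC1OC(=O)C=C[C@H]1OCc2ccc(OC)cc2
F6 | step 10 | (1R,4R,5S)-1-[(E)-heptadec-12-en-1-yl]-4-[(4-methoxybenzyl)oxy]cyclohex-2-ene-1,5-diol | CCCC/C=C/CCCCCCCCCCC[C@]1(O)C=C[C@@H](OCc2ccc(OC)cc2)[C@@H](O)C1
F7 | step 10 | (1R,2R,5R)-5-[(E)-heptadec-12-en-1-yl]-5-hydroxy-2-[(4-methoxybenzyl)oxy]cyclohex-3-en-1-yl 4-nitrobenzoate | CCCC/C=C/CCCCCCCCCCC[C@]1(O)C=C[C@@H](OCc2ccc(OC)cc2)[C@H](OC(=O)c2ccc(cc2)[N+](=O)[O-])C1
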